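**Synthesis proposal for CNP0139207.0: 7-hydroxy-5-methoxy-3-(5-methoxy-2,2-dimethylchroman-6-yl)coumarin**

Retrosynthesis: C3=C4 dehydrogenation and removal of a 7-O-methoxymethyl group lead back to a racemic 3-aryl-3,4-dihydrocoumarin, which is cut at two bonds at once, C3–aryl and O1–C2.
Enabling feature: the lactone carbon C2 lies between the ring oxygen O1 on the benzo ring and C3, which carries the chroman aryl. C2 can therefore be the carbonyl of an aryl ketone whose aryl has moved to the neighbouring diazo carbon, and the ortho-phenol is placed to close the six-membered lactone on the resulting ketene.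
The diazo ketone goes back to a 1,3-diarylpropan-1-one, cut at the future C3–C4 bond by an aldol condensation of an acetylchroman with a salicylaldehyde.
Forward: the dihydropyran ring of the chroman is made first, the two benzene rings are then joined through the three-carbon chain, and the lactone ring closes in the Wolff step before it is dehydrogenated to the 2-pyranone.
Stereochemistry: the target is achiral; C3 is racemic at the dihydrocoumarin and selenide stages and then becomes sp2, and the E-enone of the chalcone is hydrogenated.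

Key step: step 10

Assumption: the three starting materials are catalogue compounds; the diazo intermediates are handled cold and shielded from light, and the one stereocentre on the route is carried as a racemate.

Step 1
Reactants: 1 2,4-dihydroxyacetophenone; 2 3-methylbut-2-enal
Product: 4 6-acetyl-5-hydroxy-2,2-dimethyl-2H-chromene, via ortho-quinone methide dienone 3 (not isolated)
Conditions: pyridine, 140 °C, sealed tube
Reagents that add atoms: none
Why: Amine-mediated Knoevenagel-type condensation at the doubly activated carbon between the two hydroxyls, dehydration to dienone 3 and oxa-6π electrocyclisation through the non-chelated 4-hydroxyl is the established chromenylation of resacetophenone and leaves the hydrogen-bonded 2-hydroxyl free.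

Step 2
Reactants: 4 6-acetyl-5-hydroxy-2,2-dimethyl-2H-chromene
Product: 5 6-acetyl-5-hydroxy-2,2-dimethylchroman
Conditions: H2 (1 atm), 10% Pd/C, EtOAc, rt
Reagents that add atoms: none
Why: Catalytic hydrogenation of the styrene-type chromene alkene is fast at 1 atm, whereas the chelated, electron-rich aryl ketone should not be reduced under these mild conditions.

Step 3
Reactants: 5 6-acetyl-5-hydroxy-2,2-dimethylchroman
Product: 6 6-acetyl-5-methoxy-2,2-dimethylchroman
Conditions: MeI, K2CO3, DMF, 50 °C
Reagents that add atoms: iodomethane, CI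
Why: Williamson O-methylation of the only acidic site; the hydrogen-bonded phenol needs carbonate in warm DMF and excess MeI, which is routine for 2-hydroxyacetophenones.

Step 4
Reactants: 7 2,4-dihydroxy-6-methoxybenzaldehyde
Product: 8 2-hydroxy-6-methoxy-4-(methoxymethoxy)benzaldehyde
Conditions: MOMCl (1.1 equiv), iPr2NEt, CH2Cl2, 0 °C
Reagents that add atoms: chloromethyl methyl ether, COCCl
Why: Selective acetal protection: the 4-hydroxyl para to the formyl group is the more acidic and the non-chelated one, so one equivalent of MOMCl with a hindered amine should alkylate it alone, as is standard for 2,4-dihydroxybenzaldehydes.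

Step 5
Reactants: 6 6-acetyl-5-methoxy-2,2-dimethylchroman; 8 2-hydroxy-6-methoxy-4-(methoxymethoxy)benzaldehyde
Product: 10 (E)-2-hydroxy retro-chalcone (aryl ketone from the chroman half), via aldol adduct 9 (not isolated)
Conditions: KOH (50% aq.), EtOH, rt; then AcOH to pH 6
Reagents that add atoms: none
Why: Claisen–Schmidt crossed aldol condensation of a methyl ketone with a non-enolisable aldehyde, in which E1cB dehydration of aldol 9 gives the conjugated E-enone; salicylaldehydes condense as their phenoxides in concentrated KOH and the MOM acetal is base-stable.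

Step 6
Reactants: 10 (E)-2-hydroxy retro-chalcone
Product: 11 3-[2-hydroxy-6-methoxy-4-(methoxymethoxy)phenyl]-1-(5-methoxy-2,2-dimethylchroman-6-yl)propan-1-one
Conditions: H2 (1 atm), 10% Pd/C, Ph2S (0.01 equiv), EtOAc, rt
Reagents that add atoms: none
Why: Hydrogenation over sulfide-poisoned Pd/C reduces only the enone C=C bond (chalcone to dihydrochalcone) and should spare the aryl ketone, the acetal and both arenes; neutral handling keeps the 2-hydroxyaryl ketone in its open form.

Step 7
Reactants: 11 retro-dihydrochalcone with free phenol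
Product: 12 triisopropylsilyl ether of 11
Conditions: iPr3SiCl, imidazole, DMF, rt
Reagents that add atoms: chlorotriisopropylsilane, CC(C)[Si](Cl)(C(C)C)C(C)C
Why: Standard phenol silylation; masking the O–H lets the next step form the ketone enolate with one equivalent of base and stops the phenol from adding to the trifluoroacetyl group, and the bulky silyl ether tolerates aqueous amine.

Step 8
Reactants: 12 triisopropylsilyl ether of the retro-dihydrochalcone
Product: 14 silyl-protected α-diazo ketone, via α-trifluoroacetyl ketone 13 (not isolated)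
Conditions: LiN(SiMe3)2, THF, −78 °C; CF3CO2CH2CF3, −78 °C; aq. NH4Cl work-up; then MsN3, Et3N, H2O (1 equiv), MeCN, rt
Reagents that add atoms: methanesulfonyl azide, CS(=O)(=O)N=[N+]=[N-] (the two diazo nitrogens of 14); 2,2,2-trifluoroethyl trifluoroacetate, O=C(OCC(F)(F)F)C(F)(F)F (trifluoroacetyl group of 13 only)
Why: Detrifluoroacetylative Regitz-type diazo transfer: the enolate of the only enolisable position is C-trifluoroacetylated and the activated 1,3-dicarbonyl 13 takes up the diazo group from the sulfonyl azide with loss of the trifluoroacetyl group, a sequence established for aryl alkyl ketones that do not react with sulfonyl azides directly.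

Step 9
Reactants: 14 silyl-protected α-diazo ketone
Product: 15 α-diazo ketone bearing the free ortho-phenol
Conditions: Bu4NF (1.1 equiv), AcOH (1.1 equiv), THF, 0 °C, dark
Reagents that add atoms: none
Why: Fluoride cleavage of an aryl silyl ether is fast at 0 °C, and buffering with AcOH keeps the medium near neutral, which acyl-stabilised diazo compounds tolerate.

Step 10
Reactants: 15 α-diazo ketone bearing the free ortho-phenol
Product: 17 racemic 7-(methoxymethoxy)-5-methoxy-3-(5-methoxy-2,2-dimethylchroman-6-yl)-3,4-dihydrocoumarin, via aryl(2-hydroxybenzyl)ketene 16 (not isolated)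
Conditions: hν (365 nm LEDs), degassed dry MeCN (0.01 M), 20 °C
Reagents that add atoms: none
Why: Irradiation of 15 expels N2 while the chroman aryl shifts from the carbonyl carbon to the diazo carbon (photochemical Wolff rearrangement, concerted or through the singlet acyl carbene), which makes the C3–aryl bond and gives ketene 16. The closest known reactions are the photo-Wolff rearrangement of α-alkyl α-diazo aryl ketones to 2-arylalkanoic acid derivatives and the capture of Wolff ketenes by a tethered hydroxyl to give lactones. The lactone ring closes by 6-exo addition of the phenol oxygen to the sp carbonyl carbon of the ketene (the C=O stays outside the ring), forming the O1–C2 bond, and tautomerisation of the ester enol places the hydrogen on C3. The new stereocentre C3 arises by uncontrolled protonation and is racemic, which does not matter because it becomes sp2 in step 12. The step needs aryl migration to win over 1,2-hydride shift from the benzylic CH2 (back to chalcone 10) and over carbene insertion into the phenol O–H (to a 2-aroyl-2,3-dihydrobenzofuran); metal-free direct irradiation, the high migratory aptitude of the 2,4-dioxygenated aryl group and high dilution in a non-nucleophilic solvent should favour the Wolff path, and the phenol, held five atoms from the ketene carbon, should outcompete any external trap.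

Step 11
Reactants: 17 racemic 3-aryl-3,4-dihydrocoumarin
Product: 18 racemic 3-(phenylselanyl) lactone
Conditions: LiN(SiMe3)2, THF, −78 °C; PhSeBr, −78 °C
Reagents that add atoms: phenylselenenyl bromide, Br[Se]c1ccccc1
Why: α-Selenenylation of an ester enolate: C3–H is activated by both the lactone carbonyl and the aryl group, so deprotonation at −78 °C and C-trapping with PhSeBr should be clean, and the new quaternary centre is racemic and destroyed in the next step.

Step 12
Reactants: 18 racemic 3-(phenylselanyl) lactone
Product: 20 7-(methoxymethoxy)-5-methoxy-3-(5-methoxy-2,2-dimethylchroman-6-yl)coumarin, via selenoxide 19 (not isolated)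
Conditions: 30% aq. H2O2, pyridine, CH2Cl2, 0 °C to rt
Reagents that add atoms: hydrogen peroxide, OO (selenoxide oxygen of 19 only)
Why: Selenoxide syn-elimination: the only β-hydrogens are on C4, so the C3=C4 bond of the coumarin is the sole possible alkene, and formation of the conjugated 2-pyranone drives the elimination below room temperature.

Step 13
Reactants: 20 7-O-methoxymethyl coumarin
Product: 21 CNP0139207.0
Conditions: HCl (2 M aq.), MeOH, 50 °C
Reagents that add atoms: none
Why: Acid-catalysed acetal exchange with methanol removes the MOM group, while the coumarin lactone, the aryl methyl ethers and the 2,2-dimethylchroman ether are stable to dilute methanolic HCl.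

Compound list
1 | 2,4-dihydroxyacetophenone | CC(=O)c1ccc(O)cc1O | starting material
2 | 3-methylbut-2-enal | CC(C)=CC=O | starting material
3 | 4-acetyl-3-hydroxy-2-(3-methylbut-2-en-1-ylidene)cyclohexa-3,5-dien-1-one (ortho-quinone methide dienone) | CC(=O)C1=C(O)C(=CC=C(C)C)C(=O)C=C1 | intermediate (not isolated)
4 | 6-acetyl-5-hydroxy-2,2-dimethyl-2H-chromene | CC(=O)c1ccc2c(c1O)C=CC(C)(C)O2 | intermediate
5 | 6-acetyl-5-hydroxy-2,2-dimethylchroman | CC(=O)c1ccc2c(c1O)CCC(C)(C)O2 | intermediate
6 | 6-acetyl-5-methoxy-2,2-dimethylchroman | CC(=O)c1ccc2c(c1OC)CCC(C)(C)O2 | intermediate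
7 | 2,4-dihydroxy-6-methoxybenzaldehyde | COc1cc(O)cc(O)c1C=O | starting material
8 | 2-hydroxy-6-methoxy-4-(methoxymethoxy)benzaldehyde | COCOc1cc(O)c(C=O)c(OC)c1 | intermediate
9 | 3-hydroxy-3-[2-hydroxy-6-methoxy-4-(methoxymethoxy)phenyl]-1-(5-methoxy-2,2-dimethylchroman-6-yl)propan-1-one (racemic aldol adduct) | COCOc1cc(O)c(C(O)CC(=O)c2ccc3c(c2OC)CCC(C)(C)O3)c(OC)c1 | intermediate (not isolated)
10 | (E)-3-[2-hydroxy-6-methoxy-4-(methoxymethoxy)phenyl]-1-(5-methoxy-2,2-dimethylchroman-6-yl)prop-2-en-1-one | COCOc1cc(O)c(/C=C/C(=O)c2ccc3c(c2OC)CCC(C)(C)O3)c(OC)c1 | intermediate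
11 | 3-[2-hydroxy-6-methoxy-4-(methoxymethoxy)phenyl]-1-(5-methoxy-2,2-dimethylchroman-6-yl)propan-1-one | COCOc1cc(O)c(CCC(=O)c2ccc3c(c2OC)CCC(C)(C)O3)c(OC)c1 | intermediate
12 | 3-[2-methoxy-4-(methoxymethoxy)-6-(triisopropylsilyloxy)phenyl]-1-(5-methoxy-2,2-dimethylchroman-6-yl)propan-1-one | COCOc1cc(O[Si](C(C)C)(C(C)C)C(C)C)c(CCC(=O)c2ccc3c(c2OC)CCC(C)(C)O3)c(OC)c1 | intermediate
13 | 4,4,4-trifluoro-2-[2-methoxy-4-(methoxymethoxy)-6-(triisopropylsilyloxy)benzyl]-1-(5-methoxy-2,2-dimethylchroman-6-yl)butane-1,3-dione (racemic) | COCOc1cc(O[Si](C(C)C)(C(C)C)C(C)C)c(CC(C(=O)C(F)(F)F)C(=O)c2ccc3c(c2OC)CCC(C)(C)O3)c(OC)c1 | intermediate (not isolated)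
14 | 2-diazo-3-[2-methoxy-4-(methoxymethoxy)-6-(triisopropylsilyloxy)phenyl]-1-(5-methoxy-2,2-dimethylchroman-6-yl)propan-1-one | COCOc1cc(O[Si](C(C)C)(C(C)C)C(C)C)c(CC(=[N+]=[N-])C(=O)c2ccc3c(c2OC)CCC(C)(C)O3)c(OC)c1 | intermediate
15 | 2-diazo-3-[2-hydroxy-6-methoxy-4-(methoxymethoxy)phenyl]-1-(5-methoxy-2,2-dimethylchroman-6-yl)propan-1-one | COCOc1cc(O)c(CC(=[N+]=[N-])C(=O)c2ccc3c(c2OC)CCC(C)(C)O3)c(OC)c1 | intermediate
16 | 3-[2-hydroxy-6-methoxy-4-(methoxymethoxy)phenyl]-2-(5-methoxy-2,2-dimethylchroman-6-yl)prop-1-en-1-one (ketene) | COCOc1cc(O)c(CC(=C=O)c2ccc3c(c2OC)CCC(C)(C)O3)c(OC)c1 | intermediate (not isolated)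
17 | 5-methoxy-3-(5-methoxy-2,2-dimethylchroman-6-yl)-7-(methoxymethoxy)chroman-2-one (racemic) | O=C1Oc2cc(OCOC)cc(OC)c2CC1c1ccc2c(c1OC)CCC(C)(C)O2 | intermediate
18 | 5-methoxy-3-(5-methoxy-2,2-dimethylchroman-6-yl)-7-(methoxymethoxy)-3-(phenylselanyl)chroman-2-one (racemic) | O=C1Oc2cc(OCOC)cc(OC)c2CC1([Se]c1ccccc1)c1ccc2c(c1OC)CCC(C)(C)O2 | intermediate
19 | 5-methoxy-3-(5-methoxy-2,2-dimethylchroman-6-yl)-7-(methoxymethoxy)-3-(phenylseleninyl)chroman-2-one (selenoxide, diastereomer mixture) | O=C1Oc2cc(OCOC)cc(OC)c2CC1([Se](=O)c1ccccc1)c1ccc2c(c1OC)CCC(C)(C)O2 | intermediate (not isolated)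
20 | 5-methoxy-3-(5-methoxy-2,2-dimethylchroman-6-yl)-7-(methoxymethoxy)-2H-chromen-2-one | COc1c(-c2cc3c(OC)cc(OCOC)cc3oc2=O)ccc2c1CCC(C)(C)O2 | intermediate
21 | 7-hydroxy-5-methoxy-3-(5-methoxy-2,2-dimethylchroman-6-yl)-2H-chromen-2-one (CNP0139207.0) | COc1c(-c2cc3c(OC)cc(O)cc3oc2=O)ccc2c1CCC(C)(C)O2 | target

Total step count: 13 steps.
Longest linear sequence: 12 steps (steps 1 to 3 and 5 to 13, from 2,4-dihydroxyacetophenone); step 4 lies on the aldehyde branch.

Steps most likely to fail

1. Step 10 (Wolff rearrangement with lactonisation). The excited diazo ketone may lose nitrogen with 1,2-hydride shift from the benzylic CH2 instead of aryl migration, or the carbene may insert into the phenol O–H, so that little ketene is formed. Fallback, setting out from ketone 6 and aldehyde 8 and returning at coumarin 20: a Perkin–Oglialoro construction of the 3-arylcoumarin. Ketone 6 would be taken through a Willgerodt–Kindler reaction (sulfur, morpholine, 130 °C) to 2-(5-methoxy-2,2-dimethylchroman-6-yl)-1-morpholinoethane-1-thione F1. Hydrolysis (KOH, aq. EtOH, reflux, then acidification) would give (5-methoxy-2,2-dimethylchroman-6-yl)acetic acid F2. Condensation of F2 with salicylaldehyde 8 (Ac2O, Et3N, 110 °C; O-acylation, intramolecular aldol, dehydration) should give 20 directly, which then enters step 13.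

2. Step 8 (diazo transfer). C-trifluoroacetylation of the enolate next to the ortho-methoxy aryl ketone may be incomplete or go on oxygen, and the silyl ether may be partly lost in the aqueous amine medium before transfer is complete. Fallback, setting out from silyl ether 12 and returning at diazo ketone 14: the diazo group is made from a 1,2-diketone instead. The enolate of 12 (KN(SiMe3)2, THF, −78 °C) would be hydroxylated with 2-(phenylsulfonyl)-3-phenyloxaziridine to 2-hydroxy-3-[2-methoxy-4-(methoxymethoxy)-6-(triisopropylsilyloxy)phenyl]-1-(5-methoxy-2,2-dimethylchroman-6-yl)propan-1-one F3. Oxidation with Dess–Martin periodinane (CH2Cl2, rt) would give 3-[2-methoxy-4-(methoxymethoxy)-6-(triisopropylsilyloxy)phenyl]-1-(5-methoxy-2,2-dimethylchroman-6-yl)propane-1,2-dione F4. Condensation with TsNHNH2 (MeOH, rt) at the less hindered, non-conjugated C2 carbonyl would give the 2-(p-toluenesulfonylhydrazone) of that dione F5. Treating F5 with Et3N in CH2Cl2 (Bamford–Stevens-type loss of sulfinate) should give 14.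

3. Step 5 (aldol condensation). Addition to the aldehyde may be slow because it reacts as an electron-rich phenoxide, allowing retro-aldol and decomposition to compete, and the 2-hydroxychalcone may cyclise towards a flavylium salt if the work-up becomes too acidic. Fallback, setting out from aldehyde 8 and returning at dihydrochalcone 11: the phenol is capped before the condensation. Aldehyde 8 would be benzylated (BnBr, K2CO3, DMF, rt) to 2-(benzyloxy)-6-methoxy-4-(methoxymethoxy)benzaldehyde F6. Claisen–Schmidt condensation of F6 with ketone 6 (KOH, EtOH, rt) would give (E)-3-[2-(benzyloxy)-6-methoxy-4-(methoxymethoxy)phenyl]-1-(5-methoxy-2,2-dimethylchroman-6-yl)prop-2-en-1-one F7. Hydrogenation of F7 over unpoisoned 10% Pd/C (H2, 1 atm, EtOAc, rt) should saturate the enone and cleave the benzyl ether in one operation to give 11.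

Further compounds
F1 | step 10 | 2-(5-methoxy-2,2-dimethylchroman-6-yl)-1-morpholinoethane-1-thione | S=C(Cc1ccc2c(c1OC)CCC(C)(C)O2)N1CCOCC1
F2 | step 10 | (5-methoxy-2,2-dimethylchroman-6-yl)acetic acid | OC(=O)Cc1ccc2c(c1OC)CCC(C)(C)O2
F3 | step 8 | 2-hydroxy-3-[2-methoxy-4-(methoxymethoxy)-6-(triisopropylsilyloxy)phenyl]-1-(5-methoxy-2,2-dimethylchroman-6-yl)propan-1-one (racemic) | COCOc1cc(O[Si](C(C)C)(C(C)C)C(C)C)c(CC(O)C(=O)c2ccc3c(c2OC)CCC(C)(C)O3)c(OC)c1
F4 | step 8 | 3-[2-methoxy-4-(methoxymethoxy)-6-(triisopropylsilyloxy)phenyl]-1-(5-methoxy-2,2-dimethylchroman-6-yl)propane-1,2-dione | COCOc1cc(O[Si](C(C)C)(C(C)C)C(C)C)c(CC(=O)C(=O)c2ccc3c(c2OC)CCC(C)(C)O3)c(OC)c1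
F5 | step 8 | 2-(p-toluenesulfonylhydrazone) of 3-[2-methoxy-4-(methoxymethoxy)-6-(triisopropylsilyloxy)phenyl]-1-(5-methoxy-2,2-dimethylchroman-6-yl)propane-1,2-dione | COCOc1cc(O[Si](C(C)C)(C(C)C)C(C)C)c(CC(=NNS(=O)(=O)c2ccc(C)cc2)C(=O)c2ccc3c(c2OC)CCC(C)(C)O3)c(OC)c1
F6 | step 5 | 2-(benzyloxy)-6-methoxy-4-(methoxymethoxy)benzaldehyde | COCOc1cc(OCc2ccccc2)c(C=O)c(OC)c1
F7 | step 5 | (E)-3-[2-(benzyloxy)-6-methoxy-4-(methoxymethoxy)phenyl]-1-(5-methoxy-2,2-dimethylchroman-6-yl)prop-2-en-1-one | COCOc1cc(OCc2ccccc2)c(/C=C/C(=O)c2ccc3c(c2OC)CCC(C)(C)O3)c(OC)c1
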